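The ratio to watch along this row of flasks is the mean life of intermediate A on its way to intermediate B, divided by the mean life of the partner.

| flask | starting material | partner | protic impurity | time |
|---|---|---|---|---|
| dawn | 0.012 M | 0.150 M | 0.100 M | 10 h |
| autumn | 0.030 M | 0.150 M | 0.100 M | 10 h |
| winter | 0.10 M | 0.150 M | 0.100 M | 10 h |
| noon | 0.30 M | 0.150 M | 0.100 M | 10 h |
| spring | 1.0 M | 0.150 M | 0.100 M | 10 h |

    intermediate C → target (k1 = 1.2 × 10⁻⁶ s⁻¹)
    partner + protic impurity → quenched reagent (k2 = 3.4 × 10⁻⁴ M⁻¹ s⁻¹)
    partner + intermediate B → intermediate C (k3 = 0.0016 M⁻¹ s⁻¹)
    partner + intermediate A → side product (k4 = 2.5 × 10⁻⁴ M⁻¹ s⁻¹)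
    intermediate A → intermediate B (k5 = 2.7 × 10⁻⁵ s⁻¹)
    starting material + partner → intermediate A (k6 = 6.9 × 10⁻⁴ M⁻¹ s⁻¹)

- [target] at the end for dawn, autumn, winter, noon, spring, in this order
- how the row runs (falls, then rises / falls all the way / rises all the way / rises, then falls / hardly changes)

- "hardly changes" means that all values lie within two and a half points (for a concentration: within two and a half percent of the largest)
- run time (dawn): 10 h

The last step has a life of 231 h, far longer than the 10 h run, so it hands on about 4.32% of any intermediate C standing through the run, a fraction that contains no starting material. Intermediate B, with the partner as charged, lasts 1.16 h, which is shorter than the 10.3 h that intermediate A needs, so with the partner at that level the wait on the way to intermediate C lies at intermediate A. The split of intermediate A, 41.9% towards intermediate B with the partner as charged, contains no starting material either.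

The charge of starting material enters through the partner's life, a pseudo-first-order life reckoned from the two species that take the partner from the start, starting material and protic impurity, each held at its charge. In dawn that life is 6.57 h, and at the start the protic impurity takes the partner faster than the starting material does, so this reckoning expects the target at this low end to grow about in step with the charge. In spring the life shrinks to 0.384 h, which is shorter than the time intermediate A needs, so this reckoning expects intermediate A to outlast the partner in spring. The ratio of the two times, 1.57 in dawn and 26.8 in spring, is the race number, the life of intermediate A towards intermediate B over the life of the partner. The two ends join where starting material and protic impurity take the partner equally fast at the start, at a charge of 0.0493 M, so this reckoning by hand expects a rise, then a fall, with the top above that charge, and it gives no row values.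

The forecast does give them: 5.200 × 10⁻⁵ M, 1.150 × 10⁻⁴ M, 2.600 × 10⁻⁴ M, 1.700 × 10⁻⁴ M and 3.500 × 10⁻⁵ M, a row that rises, then falls, on the ground that at high loading “the starting material burns off the partner within an hour or so, before A has become B”.

The flasks give 5.66 × 10⁻⁵ M, 1.29 × 10⁻⁴ M, 2.70 × 10⁻⁴ M, 1.80 × 10⁻⁴ M and 3.31 × 10⁻⁵ M, so the row rises, then falls, and its turn, read at 0.13 M, sits at a race number of 4.48. Spring, at 26.8, ends with 0.00331% of its charge as target, and the simulated run with the partner held level lifts the spring target by a factor of 173 to 0.00571 M, the largest single effect tried. Dawn, at 1.57, gains a factor of 1.21 from the same change.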